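**Retrosynthetic overview**
- The target, benzyl tricosanoate, is acyclic and achiral. The strategy rests on C7 of the tricosanoate chain, a plain methylene that lies between the C1–C6 benzyl hexanoate arm and the C8–C23 hexadecyl arm and is brought in as the CH2 of bis(phenylsulfonyl)methane.
- Last disconnection: the two C7–H bonds go back to two C7–SO2Ph bonds (reductive desulfonylation of benzyl 7,7-bis(phenylsulfonyl)tricosanoate).
- Key disconnection: C7–C8 and C6–C7, made in one pot by alkylating the bis-sulfone first with 1-bromohexadecane and then with benzyl 6-bromohexanoate.
- The bromo ester comes from 6-bromohexanoic acid and benzyl alcohol.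
- No ring is formed at any stage; the only ring in the target, the benzyl phenyl ring, arrives with benzyl alcohol.

Key step: step 2

Remark: the chain is numbered from the ester carbonyl (C1) to the terminal methyl (C23). The target has no stereocentre, so no stereocontrol is needed. Iodide 7 is assumed to carry most of the second alkylation, with some direct displacement on bromide 3 running alongside.

**Step 1**
Reactants: 1 6-bromohexanoic acid; 2 benzyl alcohol
Product: 3 benzyl 6-bromohexanoate
Conditions: 2 (1.1 equiv), p-toluenesulfonic acid monohydrate (5 mol%), toluene, reflux, Dean–Stark trap
Reagents that add atoms: none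
Why: Fischer esterification, an acid-catalysed equilibrium pulled to the ester by azeotropic removal of water; the primary bromide is inert to the sulfonic acid catalyst.

**Step 2**
Reactants: 4 bis(phenylsulfonyl)methane; 5 1-bromohexadecane; 3 benzyl 6-bromohexanoate
Product: 8 benzyl 7,7-bis(phenylsulfonyl)tricosanoate, via 1,1-bis(phenylsulfonyl)heptadecane 6 (not isolated), via benzyl 6-iodohexanoate 7 (not isolated)
Conditions: 4 (1.05 equiv), Cs2CO3 (1.2 equiv), dry DMF, rt; 5 (1.0 equiv), 50 °C; then Cs2CO3 (2.0 equiv), Bu4NI (0.2 equiv), 3 (1.5 equiv), 80 °C
Reagents that add atoms: none
Why: Cs2CO3 deprotonates 4 to the carbanion stabilised by both sulfonyl groups, which displaces bromide from 5 by SN2 to form the C7–C8 bond and give 6; fresh Cs2CO3 then deprotonates 6, Bu4NI turns 3 into the more reactive iodide 7 by halide exchange, and a second SN2 displacement forms the C6–C7 bond, the iodide going back into the exchange cycle. The closest known reaction type is the stepwise dialkylation of bis(phenylsulfonyl)methane, a malonate-type active-methylene alkylation, run here without isolating the monoalkyl stage. No ring closes and no stereocentre arises, because C7 carries two identical sulfonyl groups. The selectivity needed is monoalkylation in the first stage; it should be secured by making 5 the limiting reagent, by the lower acidity of 6 compared with remaining 4 (so the base sits on 4), and by the greater hindrance of the anion of 6, which should react only once iodide, more base and heat are supplied. The carbonate base is too weak to enolise or cleave the benzyl ester under anhydrous conditions, and both electrophiles are unhindered primary halides.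

**Step 3**
Reactants: 8 benzyl 7,7-bis(phenylsulfonyl)tricosanoate
Product: 10 benzyl tricosanoate, via benzyl 7-(phenylsulfonyl)tricosanoate 9 (not isolated)
Conditions: SmI2 (10 equiv, 0.1 M in THF), HMPA (40 equiv), MeOH (20 equiv), −20 to 0 °C; aq. NH4Cl
Reagents that add atoms: none
Why: Reductive desulfonylation, in which electron transfer from divalent samarium (SmI2–HMPA) into each phenylsulfonyl group cleaves a C7–S bond with loss of benzenesulfinate and the carbon-centred species left at C7 is reduced and protonated by MeOH (first to racemic monosulfone 9, then to 10), while the unactivated aliphatic benzyl ester should not be reduced at low temperature without water or amine activators.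

**Compound list**
1 | 6-bromohexanoic acid | OC(=O)CCCCCBr | starting material
2 | benzyl alcohol | OCc1ccccc1 | starting material
3 | benzyl 6-bromohexanoate | BrCCCCCC(=O)OCc1ccccc1 | intermediate
4 | bis(phenylsulfonyl)methane | O=S(=O)(CS(=O)(=O)c1ccccc1)c1ccccc1 | starting material
5 | 1-bromohexadecane | CCCCCCCCCCCCCCCCBr | starting material
6 | 1,1-bis(phenylsulfonyl)heptadecane (formed in the flask, not isolated) | CCCCCCCCCCCCCCCCC(S(=O)(=O)c1ccccc1)S(=O)(=O)c1ccccc1 | intermediate
7 | benzyl 6-iodohexanoate (formed in the flask, not isolated) | ICCCCCC(=O)OCc1ccccc1 | intermediate
8 | benzyl 7,7-bis(phenylsulfonyl)tricosanoate | CCCCCCCCCCCCCCCCC(S(=O)(=O)c1ccccc1)(S(=O)(=O)c1ccccc1)CCCCCC(=O)OCc1ccccc1 | intermediate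
9 | benzyl 7-(phenylsulfonyl)tricosanoate (racemic at C7, formed in the flask, not isolated) | CCCCCCCCCCCCCCCCC(S(=O)(=O)c1ccccc1)CCCCCC(=O)OCc1ccccc1 | intermediate
10 | benzyl tricosanoate | CCCCCCCCCCCCCCCCCCCCCCC(=O)OCc1ccccc1 | target

**Total step count:** 3
**Longest linear sequence:** 3 steps (1 → 3 → 8 → 10)

**Steps most likely to fail**

1. Step 2. The second substitution at the hindered, weakly nucleophilic C7 carbanion may stall, so that the monoalkyl stage accumulates while the halo ester is used up by carbonate alkylation or elimination. Double hexadecylation in the first stage is the other hazard. The fallback gives up the linchpin and joins C7–C8 directly. It sets out from 5, which is converted with Mg turnings in THF into hexadecylmagnesium bromide F1. Commercial 7-bromoheptanoic acid (OC(=O)CCCCCCBr) is esterified with 2 under the conditions of step 1 to give benzyl 7-bromoheptanoate F2. Slow addition of F1 to F2 with Li2CuCl4 (3 mol%) and N-methylpyrrolidone (4 equiv) in THF at 0 °C, a copper-catalysed alkyl–alkyl cross-coupling that tolerates esters, should give the C23 chain directly. The fallback comes back to the route at 10.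

2. Step 3. The benzyl ester may be lost by reductive benzylic C–O cleavage, the C7 organosamarium may attack the C1 ester with six-membered ring closure before it is protonated, or the second C–S cleavage may stop short. The fallback sets out from 8 and uses Mg turnings in MeOH at 50 °C, a dissolving-metal desulfonylation known for geminal bis-sulfones. The magnesium methoxide formed should also exchange the ester, giving methyl tricosanoate F3. Transesterification of F3 with an excess of 2 and catalytic Ti(OiPr)4 at 110 °C, with methanol distilled off, comes back to the route at 10.

3. Step 1. The equilibrium may not go to completion, and benzyl alcohol may self-condense to its ether under acid, which complicates purification. The fallback sets out from 1, which is treated with oxalyl chloride and catalytic DMF in CH2Cl2 to give 6-bromohexanoyl chloride F4. Irreversible acylation of 2 with F4 and pyridine in CH2Cl2 at 0 °C comes back to the route at 3.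

**Further compounds**
F1 | step 2 | hexadecylmagnesium bromide | CCCCCCCCCCCCCCCC[Mg]Br
F2 | step 2 | benzyl 7-bromoheptanoate | BrCCCCCCC(=O)OCc1ccccc1
F3 | step 3 | methyl tricosanoate | CCCCCCCCCCCCCCCCCCCCCCC(=O)OC
F4 | step 1 | 6-bromohexanoyl chloride | ClC(=O)CCCCCBr
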